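The ten-membered ring is released, not closed. C1 and C6 face each other 1,6 across the carbocycle; C6 ends as the oxygen-bearing lactone carbon and C1 as the alkene carbon next to the C10 ester, so each can be written as a ketone and the pair as a tetrasubstituted alkene shared by six-membered rings A and B of a Birch-type hexahydronaphthalene. Ozonolysis of that ring-fusion alkene in diene diester 17 gives cyclodecenedione β-keto ester 19 in one operation. Compound 17 already carries C7, C8 and C9, set on the tetralin stage of ring B, with O8 and O9 under different ethers and C12 as an ester.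

Key step: step 11

Remark 1: locants are the germacrane locants of the target (ring C1–C10; C11(=C13)–C12 lactone arm on C7; C14 ester carbon on C10; C15 methyl on C4; O6, O8, O9 on C6, C8, C9); ring A is C1–C6, ring B is C1, C6–C10.
Remark 2: the SMILES is taken as the definition of the target: 4R,5R,6S,7S,8R,9R, i.e. a cis-fused C6–C7 lactone, O8 cis and O9 trans to the C7 arm, and a trans C4–C5 epoxide.
Remark 3: C10 (in 9–19), C5 (in 22–24) and C11 (in 28, 29) are passing stereocentres that end trigonal; 9–17 are drawn with the C10 ester cis to the C7 arm, C5 and C11 are left undefined.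
Remark 4: ester 1 is taken as a catalogue compound; if only the parent acid is on offer, a Fischer esterification precedes step 1.
Remark 5: from step 15 on, temperatures stay at or below room temperature, because the 1(10),4-diene is a 1,5-diene that could undergo Cope rearrangement on heating.

Step 1
Reactants: 1 methyl 2-(2-bromo-4-methylphenyl)acetate; 2 acrolein diethyl acetal
Product: 4 methyl 2-{4-methyl-2-[(E)-3-oxoprop-1-enyl]phenyl}acetate, via Heck acetal 3 (not isolated)
Conditions: Pd(OAc)2 (3 mol %), nBu4NOAc, K2CO3, KCl, DMF, 90 °C; then 2 M HCl, rt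
Reagents that add atoms: acrolein diethyl acetal (2), C=CC(OCC)OCC; water, O
Why: Heck arylation of the acetal-masked acrolein attaches C7–C9 to C6 with (E) geometry through syn insertion and syn β-hydride elimination, and mild acid then unmasks the aldehyde; no stereocentre is formed.

Step 2
Reactants: 4 methyl 2-{4-methyl-2-[(E)-3-oxoprop-1-enyl]phenyl}acetate; 5 dimethyl malonate
Product: 6 dimethyl 2-{(1R)-1-[2-(2-methoxy-2-oxoethyl)-5-methylphenyl]-3-oxopropyl}malonate
Conditions: (S)-2-{bis[3,5-bis(trifluoromethyl)phenyl](trimethylsilyloxy)methyl}pyrrolidine (10 mol %), EtOH, 0 °C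
Reagents that add atoms: dimethyl malonate (5), COC(=O)CC(=O)OC
Why: Asymmetric Michael addition under iminium-ion organocatalysis: the diarylsilyloxymethyl group of the (S)-pyrrolidine shields one face of the (E)-iminium ion, the malonate adds to C7 from the open face, and this fixes C7 in the (R) sense that places C11 on the face later shared by O8.

Step 3
Reactants: 6 dimethyl 2-{(1R)-1-[2-(2-methoxy-2-oxoethyl)-5-methylphenyl]-3-oxopropyl}malonate
Product: 7 dimethyl 2-[(1R)-4-(methoxycarbonyl)-7-methyl-1,2-dihydronaphthalen-1-yl]malonate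
Conditions: NaOMe (2.2 equiv), MeOH, 0 °C → rt; then AcOH
Reagents that add atoms: none
Why: Intramolecular aldol condensation: the arylacetate enolate (C10) closes ring B on the C9 aldehyde and E1cB loss of water gives the styrene-conjugated enoate, while the malonate, present as its sodium salt, cannot be expelled in a retro-Michael step, so C7 keeps its configuration.

Step 4
Reactants: 7 dimethyl 2-[(1R)-4-(methoxycarbonyl)-7-methyl-1,2-dihydronaphthalen-1-yl]malonate
Product: 8 methyl (4R)-4-(2-methoxy-2-oxoethyl)-6-methyl-3,4-dihydronaphthalene-1-carboxylate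
Conditions: LiCl, H2O, DMSO, 150 °C
Reagents that add atoms: none
Why: Krapcho dealkoxycarbonylation: chloride demethylates one malonate ester, the carboxylate loses CO2 and the enolate is protonated by water, which leaves the C11–C12 acetate arm; the conjugated C14 ester and C7 are untouched.

Step 5
Reactants: 8 methyl (4R)-4-(2-methoxy-2-oxoethyl)-6-methyl-3,4-dihydronaphthalene-1-carboxylate
Product: 9 methyl (1R,4S)-4-(2-methoxy-2-oxoethyl)-6-methyl-1,4-dihydronaphthalene-1-carboxylate (1,4-cis)
Conditions: LiN(iPr)2 (2.3 equiv), THF–DMPU, −78 °C; then AcOH, −78 °C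
Reagents that add atoms: none
Why: Deconjugative protonation of an extended enolate: both esters are deprotonated (which also suppresses Claisen chemistry) and kinetic protonation of the dienolate at its α-carbon C10 moves the alkene to C8=C9; the proton should enter anti to the pseudoaxial C7 arm to give the 1,4-cis ester, a centre that loses its configuration after step 11.

Step 6
Reactants: 9 methyl (1R,4S)-4-(2-methoxy-2-oxoethyl)-6-methyl-1,4-dihydronaphthalene-1-carboxylate
Product: 11 methyl (3aR,4R,5S,9bR)-4-hydroxy-8-methyl-2-oxo-1,2,3a,4,5,9b-hexahydronaphtho[2,1-b]furan-5-carboxylate (cis-fused 8,12-lactone; O9–H trans to O8), via epoxide 10 (not isolated)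
Conditions: mCPBA, CH2Cl2, 0 °C; then CSA (10 mol %), H2O (1 equiv), rt
Reagents that add atoms: 3-chloroperbenzoic acid, OOC(=O)c1cccc(Cl)c1; water, O
Why: Prilezhaev epoxidation followed by acid-catalysed epoxy ester lactonisation: the peracid approaches C8=C9 from the face opposite the pseudoaxial C7 arm, and the C12 ester carbonyl then opens the epoxide at C8 with inversion (5-exo), so O8 ends cis to C11 in a cis-fused γ-lactone and the former epoxide oxygen stays on C9, trans to O8.

Step 7
Reactants: 11 hydroxy lactone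
Product: 12 methyl (3aR,4R,5S,9bR)-4-(methoxymethoxy)-8-methyl-2-oxo-1,2,3a,4,5,9b-hexahydronaphtho[2,1-b]furan-5-carboxylate
Conditions: MOMCl, iPr2NEt, CH2Cl2, 0 °C → rt
Reagents that add atoms: chloromethyl methyl ether, COCCl
Why: MOM ether formation (O-alkylation of the alcohol by the α-chloro ether in the presence of a hindered amine) marks O9, the future acetate site, with a group that is later removed independently of the O8 silyl ether; no stereocentre is affected.

Step 8
Reactants: 12 MOM-protected lactone ester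
Product: 15 (1S,2R,3R,4R)-3-[tert-butyl(dimethyl)silyl]oxy-4-(carboxymethyl)-2-(methoxymethoxy)-6-methyl-1,2,3,4-tetrahydronaphthalene-1-carboxylic acid, via dilithium hydroxy dicarboxylate 13 (not isolated), via tris-silyl derivative 14 (not isolated)
Conditions: LiOH, THF/MeOH/H2O, 40 °C, then evaporation to dryness; TBSOTf, 2,6-lutidine, CH2Cl2, −78 → 0 °C; AcOH/THF/H2O, rt
Reagents that add atoms: lithium hydroxide, [Li+].[OH-]; tert-butyldimethylsilyl triflate, CC(C)(C)[Si](C)(C)OS(=O)(=O)C(F)(F)F
Why: Saponification, in-flask silylation and selective silyl ester hydrolysis: hydroxide opens the lactone and cleaves the C14 ester, the C8 hydroxyl of the dicarboxylate is silylated before it can relactonise, and the two silyl esters are hydrolysed under conditions that leave the secondary silyl ether intact; C7–C9 are untouched and C10 is of no consequence.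

Step 9
Reactants: 15 tetralin diacid
Product: 16 (1S,2R,3R,4R)-3-[tert-butyl(dimethyl)silyl]oxy-4-(carboxymethyl)-2-(methoxymethoxy)-6-methyl-1,2,3,4,5,8-hexahydronaphthalene-1-carboxylic acid
Conditions: Li, NH3(l), THF, t-BuOH, −78 → −33 °C; then NH4Cl
Reagents that add atoms: none
Why: Birch reduction: the carboxylates resist reduction, the trialkylbenzene takes up two electrons and two protons at the unsubstituted, para-related C2 and C5, and the alkyl-bearing carbons stay sp2, which places the tetrasubstituted alkene at the C1–C6 ring fusion and the trisubstituted one at C3=C4; no stereocentre is created.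

Step 10
Reactants: 16 hexahydronaphthalene diacid
Product: 17 methyl (1S,2R,3R,4R)-3-[tert-butyl(dimethyl)silyl]oxy-4-(2-methoxy-2-oxoethyl)-2-(methoxymethoxy)-6-methyl-1,2,3,4,5,8-hexahydronaphthalene-1-carboxylate (Birch diene diester; rings A and B fused at C1=C6)
Conditions: Me3SiCHN2, MeOH/toluene, 0 °C
Reagents that add atoms: (trimethylsilyl)diazomethane, C[Si](C)(C)C=[N+]=[N-]
Why: Esterification with a diazoalkane (protonation of the diazo carbon by the acid, then SN2 loss of N2) works under neutral conditions, so the β,γ-unsaturated C14 ester is not drawn into conjugation.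

Step 11
Reactants: 17 Birch diene diester
Product: 19 methyl (1R,2R,3R,4S,7Z)-3-[tert-butyl(dimethyl)silyl]oxy-4-(2-methoxy-2-oxoethyl)-2-(methoxymethoxy)-7-methyl-5,10-dioxocyclodec-7-ene-1-carboxylate (cyclodecene-1,6-dione β-keto ester), via ozonide 18 (not isolated)
Conditions: O3/O2, CH2Cl2, −78 °C, Sudan Red 7B as end-point indicator; then PPh3, −78 °C → rt; crude 19 used at once
Reagents that add atoms: ozone, [O-][O+]=O
Why: Ozone adds as a 1,3-dipole to the tetrasubstituted C1=C6 alkene, the primary ozonide cycloreverts to a ketone and a carbonyl oxide that stay tied together by the two ring arms and recombine to ozonide 18, and PPh3 reduces the peroxide to the C1 and C6 ketones (Criegee mechanism). The closest known reaction type is the ozonolytic opening of the ring-fusion alkene of octalins and of Birch-type hexahydronaphthalenes to cyclodecane-1,6-diones. No ring is closed by bond formation: the ten-membered carbocycle appears because the bond shared by rings A and B is cut, so no closure mode applies. No stereocentre is created; C7, C8 and C9 pass from ring B unchanged and C10, now flanked by two carbonyl groups, may epimerise without consequence. The step needs chemoselectivity for C1=C6 over the trisubstituted C3=C4 alkene, and the substrate secures it through the higher substitution (electron richness) of the ring-fusion alkene, supported by −78 °C and by stopping the ozone stream when Sudan Red 7B fades.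

Step 12
Reactants: 19 cyclodecene-1,6-dione β-keto ester
Product: 20 (Z)-enol triflate of 19 [C1(OTf)=C10(CO2Me); triflate cis to the ester; C2 cis to C9]
Conditions: LiOTf, Et3N, Tf2O, CH2Cl2, −78 → 0 °C
Reagents that add atoms: triflic anhydride, O=S(=O)(OS(=O)(=O)C(F)(F)F)C(F)(F)F
Why: O-Sulfonylation of a β-keto ester enolate: Et3N removes only the doubly activated C10 hydrogen, lithium chelation between the enolate oxygen and the ester carbonyl gives the (Z)-triflate (OTf cis to CO2Me, C2 cis to C9 in the ring), and the C6 ketone is not enolised at this temperature.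

Step 13
Reactants: 20 (Z)-enol triflate
Product: 21 enoate [C1H=C10(CO2Me) with C2 cis to C9; C6 ketone; (Z)-C3=C4]
Conditions: Pd(OAc)2 (5 mol %), PPh3 (10 mol %), nBu3N, HCO2H, DMF, 60 °C
Reagents that add atoms: none
Why: Palladium-catalysed formate reduction of a vinyl triflate (oxidative addition to zerovalent palladium, exchange of triflate for formate, loss of CO2, C–H reductive elimination) replaces OTf by H with retention of the alkene geometry.

Step 14
Reactants: 21 enoate
Product: 22 5-hydroxy ketone (α-ketol of 21; C5 epimers)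
Conditions: KN(SiMe3)2 (1.05 equiv), THF, −78 °C; 2-(benzenesulfonyl)-3-phenyloxaziridine, −78 °C; then AcOH, −78 °C
Reagents that add atoms: 2-(benzenesulfonyl)-3-phenyloxaziridine, O=S(=O)(N1OC1c1ccccc1)c1ccccc1
Why: Enolate hydroxylation with an N-sulfonyloxaziridine: the C5 hydrogens, α to the ketone and allylic, are removed first, the dienolate takes up electrophilic oxygen at its α-carbon, and the configuration of the new C5 carbinol is irrelevant because C5 becomes trigonal in step 15.

Step 15
Reactants: 22 5-hydroxy ketone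
Product: 25 (E)-enone [C4=C5 conjugated to the C6 ketone; C3 saturated], via sulfonylhydrazide 23 (not isolated), via allylic diazene 24 (not isolated)
Conditions: PPh3, DEAD, 2-nitrobenzenesulfonylhydrazide, N-methylmorpholine, −30 → 23 °C
Reagents that add atoms: none
Why: Reductive 1,3-transposition of an allylic alcohol through a monoalkyl diazene: Mitsunobu substitution at C5 by the sulfonylhydrazide, loss of sulfinic acid and retro-ene loss of N2 deliver hydrogen to C3 and shift the alkene to C4=C5; because allylic 1,3-strain in the (Z)-C3=C4 alkene keeps H5 in the alkene plane and C6 out of it, C6 should end trans to C3, i.e. the (E)-enone, from either C5 epimer.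

Step 16
Reactants: 25 (E)-enone
Product: 27 cis-fused 6,12-lactone [O6 cis to C11; (E)-C4=C5; 8-OTBS; 9-OMOM], via allylic alcohol 26 (not isolated)
Conditions: NaBH4, CeCl3·7H2O, MeOH, −78 °C; then PPTS (cat.), CH2Cl2, rt
Reagents that add atoms: none
Why: Luche 1,2-reduction then acid-catalysed lactonisation: hydride should reach the C6 carbonyl from the peripheral face anti to C8 (Felkin–Anh with ring carbon C8 as the large group), which puts O6 on the same side as C11 (the C6 configuration of the target), and this γ-hydroxy ester closes to the cis-fused lactone with loss of methanol.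

Step 17
Reactants: 27 cis-fused 6,12-lactone
Product: 30 α-methylene lactone (C11=C13), via Mannich base 28 (not isolated), via ammonium iodide 29 (not isolated)
Conditions: LiN(iPr)2 (1.2 equiv), THF, −78 °C; CH2=NMe2+ I−, −78 → 0 °C; MeI, CH2Cl2, rt; aq NaHCO3, rt
Reagents that add atoms: N,N-dimethylmethyleneiminium iodide, C=[N+](C)C.[I-]
Why: α-Methylenation of a lactone through a Mannich base (aminomethylation of the enolate with Eschenmoser's salt, quaternisation, E1cB elimination): the lactone C11–H is the only readily accessible α-hydrogen (the enoate has none and its γ-hydrogens at C2 lie trans to the ester), and loss of trimethylamine gives the exocyclic C11=C13 alkene, which removes the C11 stereocentre.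

Step 18
Reactants: 30 α-methylene lactone
Product: 31 9-hydroxy compound (O8–TBS kept)
Conditions: Me2BBr, CH2Cl2, −78 °C; then aq NaHCO3
Reagents that add atoms: none
Why: Acetal cleavage by a boron Lewis acid: Me2BBr coordinates the MOM acetal and bromide breaks it at −78 °C, which frees O9 while the TBS ether, the esters, the lactone and the alkenes are left alone.

Step 19
Reactants: 31 9-hydroxy compound
Product: 32 9-acetate
Conditions: Ac2O, pyridine, DMAP (cat.), CH2Cl2, 0 °C
Reagents that add atoms: acetic anhydride, CC(=O)OC(C)=O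
Why: DMAP-catalysed acylation (nucleophilic catalysis) acetylates O9, the only free hydroxyl.

Step 20
Reactants: 32 9-acetate
Product: 33 8-hydroxy 9-acetate
Conditions: HF·pyridine, pyridine, THF, 0 °C → rt
Reagents that add atoms: none
Why: Fluoride-driven desilylation: buffered HF·pyridine cleaves the O8 silyl ether through the strong Si–F bond without acyl migration or lactone opening.

Step 21
Reactants: 33 8-hydroxy 9-acetate
Product: 34 8-methacrylate 9-acetate (4,5-alkene precursor of the target)
Conditions: methacrylic anhydride, Et3N, DMAP (cat.), CH2Cl2, 0 °C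
Reagents that add atoms: methacrylic anhydride, C=C(C)C(=O)OC(=O)C(C)=C
Why: DMAP-catalysed acylation with the anhydride should esterify O8 rapidly at 0 °C, before this hydroxyl (cis to C11) can attack the lactone carbonyl.

Step 22
Reactants: 34 8-methacrylate 9-acetate
Product: 35 target
Conditions: mCPBA, NaHCO3, CH2Cl2, 0 °C
Reagents that add atoms: 3-chloroperbenzoic acid, OOC(=O)c1cccc(Cl)c1
Why: Prilezhaev epoxidation: C4=C5 is the only alkene not conjugated to a carbonyl group, and with H6 eclipsing the alkene (allylic 1,3-strain with C15) the ring covers the face that carries C7, so the peracid should add to the exposed face syn to O6 and, the alkene being (E), deliver the trans (4R,5R) epoxide of the target.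

Compound list

1 | methyl 2-(2-bromo-4-methylphenyl)acetate | COC(=O)Cc1ccc(C)cc1Br | starting material
2 | acrolein diethyl acetal | C=CC(OCC)OCC | starting material
3 | methyl 2-{2-[(E)-3,3-diethoxyprop-1-enyl]-4-methylphenyl}acetate (Heck acetal) | CCOC(OCC)/C=C/c1cc(C)ccc1CC(=O)OC | intermediate
4 | methyl 2-{4-methyl-2-[(E)-3-oxoprop-1-enyl]phenyl}acetate | O=C/C=C/c1cc(C)ccc1CC(=O)OC | intermediate
5 | dimethyl malonate | COC(=O)CC(=O)OC | starting material
6 | dimethyl 2-{(1R)-1-[2-(2-methoxy-2-oxoethyl)-5-methylphenyl]-3-oxopropyl}malonate | O=CC[C@H](C(C(=O)OC)C(=O)OC)c1cc(C)ccc1CC(=O)OC | intermediate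
7 | dimethyl 2-[(1R)-4-(methoxycarbonyl)-7-methyl-1,2-dihydronaphthalen-1-yl]malonate | COC(=O)C1=CC[C@H](C(C(=O)OC)C(=O)OC)c2cc(C)ccc21 | intermediate
8 | methyl (4R)-4-(2-methoxy-2-oxoethyl)-6-methyl-3,4-dihydronaphthalene-1-carboxylate | COC(=O)C1=CC[C@H](CC(=O)OC)c2cc(C)ccc21 | intermediate
9 | methyl (1R,4S)-4-(2-methoxy-2-oxoethyl)-6-methyl-1,4-dihydronaphthalene-1-carboxylate (1,4-cis) | COC(=O)[C@@H]1C=C[C@H](CC(=O)OC)c2cc(C)ccc21 | intermediate
10 | 2,3-epoxide of 9, oxirane on the face opposite the C1 and C4 substituents | COC(=O)[C@@H]1[C@H]2O[C@H]2[C@H](CC(=O)OC)c3cc(C)ccc31 | intermediate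
11 | methyl (3aR,4R,5S,9bR)-4-hydroxy-8-methyl-2-oxo-1,2,3a,4,5,9b-hexahydronaphtho[2,1-b]furan-5-carboxylate | COC(=O)[C@@H]1[C@@H](O)[C@H](OC(=O)C2)[C@H]2c3cc(C)ccc31 | intermediate
12 | methyl (3aR,4R,5S,9bR)-4-(methoxymethoxy)-8-methyl-2-oxo-1,2,3a,4,5,9b-hexahydronaphtho[2,1-b]furan-5-carboxylate | COC(=O)[C@@H]1[C@@H](OCOC)[C@H](OC(=O)C2)[C@H]2c3cc(C)ccc31 | intermediate
13 | dilithium (1S,2R,3R,4R)-4-(carboxylatomethyl)-3-hydroxy-2-(methoxymethoxy)-6-methyl-1,2,3,4-tetrahydronaphthalene-1-carboxylate | [Li+].[Li+].[O-]C(=O)[C@@H]1[C@@H](OCOC)[C@H](O)[C@H](CC([O-])=O)c2cc(C)ccc21 | intermediate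
14 | bis(tert-butyldimethylsilyl) ester of 15 (O8 silyl ether, two silyl esters) | CC(C)(C)[Si](C)(C)OC(=O)[C@@H]1[C@@H](OCOC)[C@H](O[Si](C)(C)C(C)(C)C)[C@H](CC(=O)O[Si](C)(C)C(C)(C)C)c2cc(C)ccc21 | intermediate
15 | (1S,2R,3R,4R)-3-[tert-butyl(dimethyl)silyl]oxy-4-(carboxymethyl)-2-(methoxymethoxy)-6-methyl-1,2,3,4-tetrahydronaphthalene-1-carboxylic acid | OC(=O)[C@@H]1[C@@H](OCOC)[C@H](O[Si](C)(C)C(C)(C)C)[C@H](CC(O)=O)c2cc(C)ccc21 | intermediate
16 | (1S,2R,3R,4R)-3-[tert-butyl(dimethyl)silyl]oxy-4-(carboxymethyl)-2-(methoxymethoxy)-6-methyl-1,2,3,4,5,8-hexahydronaphthalene-1-carboxylic acid | OC(=O)[C@@H]1[C@@H](OCOC)[C@H](O[Si](C)(C)C(C)(C)C)[C@H](CC(O)=O)C2=C1CC=C(C)C2 | intermediate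
17 | methyl (1S,2R,3R,4R)-3-[tert-butyl(dimethyl)silyl]oxy-4-(2-methoxy-2-oxoethyl)-2-(methoxymethoxy)-6-methyl-1,2,3,4,5,8-hexahydronaphthalene-1-carboxylate (Birch diene diester) | COC(=O)[C@@H]1[C@@H](OCOC)[C@H](O[Si](C)(C)C(C)(C)C)[C@H](CC(=O)OC)C2=C1CC=C(C)C2 | intermediate
18 | ozonide of 17 across C1 and C6 (1,2,4-trioxolane; configuration at C1 and C6 not defined) | COC(=O)[C@@H]1[C@@H](OCOC)[C@H](O[Si](C)(C)C(C)(C)C)[C@H](CC(=O)OC)C23C/C(C)=C\CC1(O2)OO3 | intermediate
19 | methyl (1R,2R,3R,4S,7Z)-3-[tert-butyl(dimethyl)silyl]oxy-4-(2-methoxy-2-oxoethyl)-2-(methoxymethoxy)-7-methyl-5,10-dioxocyclodec-7-ene-1-carboxylate | COC(=O)[C@@H]1[C@@H](OCOC)[C@H](O[Si](C)(C)C(C)(C)C)[C@H](CC(=O)OC)C(=O)C/C(C)=C\CC1=O | intermediate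
20 | (Z)-enol triflate of 19 at C1, triflate cis to the C10 ester, C6 ketone and (Z)-C3=C4 retained | CC(C)(C)[Si](C)(C)O[C@@H]1[C@H](CC(=O)OC)C(=O)C/C(C)=C\C/C(OS(=O)(=O)C(F)(F)F)=C(/C(=O)OC)[C@H]1OCOC | intermediate
21 | enoate: 20 with H in place of OTf (C1H=C10 ester alkene with C2 cis to C9) | CC(C)(C)[Si](C)(C)O[C@@H]1[C@H](CC(=O)OC)C(=O)C/C(C)=C\C/C=C(/C(=O)OC)[C@H]1OCOC | intermediate
22 | 5-hydroxy derivative of 21 (α-ketol, C5 not defined) | CC(C)(C)[Si](C)(C)O[C@@H]1[C@H](CC(=O)OC)C(=O)C(O)/C(C)=C\C/C=C(/C(=O)OC)[C@H]1OCOC | intermediate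
23 | N-(C5-alkyl)-N-(2-nitrophenylsulfonyl)hydrazine from 22 | CC(C)(C)[Si](C)(C)O[C@@H]1[C@H](CC(=O)OC)C(=O)C(N(N)S(=O)(=O)c2ccccc2[N+](=O)[O-])/C(C)=C\C/C=C(/C(=O)OC)[C@H]1OCOC | intermediate
24 | C5 allylic diazene | CC(C)(C)[Si](C)(C)O[C@@H]1[C@H](CC(=O)OC)C(=O)C(N=N)/C(C)=C\C/C=C(/C(=O)OC)[C@H]1OCOC | intermediate
25 | (E)-enone: C4=C5 conjugated to the C6 ketone, C3 saturated, enoate unchanged | CC(C)(C)[Si](C)(C)O[C@@H]1[C@H](CC(=O)OC)C(=O)/C=C(C)/CC/C=C(/C(=O)OC)[C@H]1OCOC | intermediate
26 | C6 allylic alcohol of 25, O6 cis to C11 | CC(C)(C)[Si](C)(C)O[C@@H]1[C@H](CC(=O)OC)[C@H](O)/C=C(C)/CC/C=C(/C(=O)OC)[C@H]1OCOC | intermediate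
27 | cis-fused 6,12-lactone with (E)-C4=C5, 8-OTBS and 9-OMOM | CC(C)(C)[Si](C)(C)O[C@@H]1[C@@H]2CC(=O)O[C@@H]2/C=C(C)/CC/C=C(/C(=O)OC)[C@H]1OCOC | intermediate
28 | 11-(dimethylaminomethyl) lactone (C11 not defined) | CC(C)(C)[Si](C)(C)O[C@@H]1[C@@H]2C(CN(C)C)C(=O)O[C@@H]2/C=C(C)/CC/C=C(/C(=O)OC)[C@H]1OCOC | intermediate
29 | 11-(trimethylammoniomethyl) lactone iodide | CC(C)(C)[Si](C)(C)O[C@@H]1[C@@H]2C(C[N+](C)(C)C)C(=O)O[C@@H]2/C=C(C)/CC/C=C(/C(=O)OC)[C@H]1OCOC.[I-] | intermediate
30 | α-methylene lactone (C11=C13) with 8-OTBS and 9-OMOM | CC(C)(C)[Si](C)(C)O[C@@H]1[C@@H]2C(=C)C(=O)O[C@@H]2/C=C(C)/CC/C=C(/C(=O)OC)[C@H]1OCOC | intermediate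
31 | 9-hydroxy α-methylene lactone with 8-OTBS | CC(C)(C)[Si](C)(C)O[C@@H]1[C@@H]2C(=C)C(=O)O[C@@H]2/C=C(C)/CC/C=C(/C(=O)OC)[C@H]1O | intermediate
32 | 9-acetate with 8-OTBS | CC(C)(C)[Si](C)(C)O[C@@H]1[C@@H]2C(=C)C(=O)O[C@@H]2/C=C(C)/CC/C=C(/C(=O)OC)[C@H]1OC(C)=O | intermediate
33 | 8-hydroxy 9-acetate | O[C@@H]1[C@@H]2C(=C)C(=O)O[C@@H]2/C=C(C)/CC/C=C(/C(=O)OC)[C@H]1OC(C)=O | intermediate
34 | 8-methacrylate 9-acetate with (E)-C4=C5 (4,5-alkene precursor of the target) | C=C(C)C(=O)O[C@@H]1[C@@H]2C(=C)C(=O)O[C@@H]2/C=C(C)/CC/C=C(/C(=O)OC)[C@H]1OC(C)=O | intermediate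
35 | target | C=C(C)C(=O)O[C@@H]1[C@@H]2C(=C)C(=O)O[C@@H]2[C@H]2O[C@]2(C)CC/C=C(/C(=O)OC)[C@H]1OC(C)=O | target

Total step count: 22. Longest linear sequence: 22 steps (from 1).

Steps most likely to fail

Step 11. Ozone may also attack the trisubstituted C3=C4 alkene, or over-oxidise once the ring-fusion alkene is consumed (loss of chemoselectivity). The fallback sets out from 17 and uses an oxidant that discriminates by alkene substitution more sharply than ozone: one equivalent of mCPBA (NaHCO3, CH2Cl2, −20 °C) should epoxidise only the tetrasubstituted alkene to give ring-fusion epoxide F1, and H5IO6 in wet THF (hydrolysis of the ditertiary epoxide and glycol cleavage in one flask) then cuts the same C1–C6 bond and comes back to the route at 19.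

Step 15. The Mitsunobu displacement at the hindered α-ketol carbon may stall, or the diazene may tautomerise to an α-keto hydrazone faster than it loses N2. The fallback sets out from 22 and postpones the transposition until the ketone is gone: NaBH4 and CeCl3·7H2O in MeOH at −78 °C give diol ester F2, which lactonises through O6 (PPTS) to hydroxy lactone F3; the same reductive transposition (PPh3, DEAD, 2-nitrobenzenesulfonylhydrazide) is then run on this ordinary secondary allylic alcohol through hydrazide F4 and diazene F5, which has no carbonyl beside the N=N unit, and comes back to the route at 27, by-passing 25 and 26.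

Step 16. Hydride may be delivered to the other face of the C6 carbonyl (poor or reversed facial selectivity), which would lead to the trans-fused lactone. The fallback sets out from 25 and corrects C6 by inversion: the reduction is worked up cold and without acid so that the C6 epimer, epi-alcohol F6, does not lactonise; a Mitsunobu reaction with 4-nitrobenzoic acid (PPh3, DIAD, THF, 0 °C) gives nitrobenzoate F7 with the required C6 configuration, and K2CO3 in MeOH removes the aroyl group to come back to the route at 26, which lactonises to 27 as before.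

Further compounds
F1 | step 11 | C1–C6 epoxide of 17 (either face) | COC(=O)[C@@H]1[C@@H](OCOC)[C@H](O[Si](C)(C)C(C)(C)C)[C@H](CC(=O)OC)C23CC(C)=CCC13O2
F2 | step 15 | 5,6-diol ester from 22 (O6 cis to C11, C5 not defined) | CC(C)(C)[Si](C)(C)O[C@@H]1[C@H](CC(=O)OC)[C@H](O)C(O)/C(C)=C\C/C=C(/C(=O)OC)[C@H]1OCOC
F3 | step 15 | 5-hydroxy cis-fused 6,12-lactone with (Z)-C3=C4 | CC(C)(C)[Si](C)(C)O[C@@H]1[C@@H]2CC(=O)O[C@@H]2C(O)/C(C)=C\C/C=C(/C(=O)OC)[C@H]1OCOC
F4 | step 15 | N-(C5-alkyl)-N-(2-nitrophenylsulfonyl)hydrazine of the lactone | CC(C)(C)[Si](C)(C)O[C@@H]1[C@@H]2CC(=O)O[C@@H]2C(N(N)S(=O)(=O)c3ccccc3[N+](=O)[O-])/C(C)=C\C/C=C(/C(=O)OC)[C@H]1OCOC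
F5 | step 15 | C5 allylic diazene of the lactone | CC(C)(C)[Si](C)(C)O[C@@H]1[C@@H]2CC(=O)O[C@@H]2C(N=N)/C(C)=C\C/C=C(/C(=O)OC)[C@H]1OCOC
F6 | step 16 | C6 epimer of allylic alcohol 26 | CC(C)(C)[Si](C)(C)O[C@@H]1[C@H](CC(=O)OC)[C@@H](O)/C=C(C)/CC/C=C(/C(=O)OC)[C@H]1OCOC
F7 | step 16 | 4-nitrobenzoate of 26 (C6 inverted relative to F6) | CC(C)(C)[Si](C)(C)O[C@@H]1[C@H](CC(=O)OC)[C@H](OC(=O)c2ccc(cc2)[N+](=O)[O-])/C=C(C)/CC/C=C(/C(=O)OC)[C@H]1OCOC
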